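**Retrosynthetic overview**
1. The target is a linear tridepside: ring A (methyl orsellinate) is acylated at O4 by ring B, and ring B at O4' by ring C; rings B and C are both 2,4-dihydroxy-6-methylbenzoyl units.
2. The plan rests on ring C: its carboxyl-bearing C1'' sits between methyl-bearing C6'' and hydroxyl-bearing C2'', so C1''/C6'' (with the methyl and the ester carbonyl) are an aryl but-2-ynoate and C2''–C5'' are the four carbons of 1-methoxy-1,3-bis(trimethylsilyloxy)buta-1,3-diene.
3. Cutting C1''–C2'' and C5''–C6'' (Diels–Alder benzannulation) leads to the 4'-O-but-2-ynoate of the didepside, made by acylating its only non-chelated phenol with but-2-ynoic acid.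
4. Ring B has the same pattern and is cut the same way back to methyl orsellinate 4-O-but-2-ynoate; ring A is bought, ring B is formed first, ring C last.
5. The chelated ortho-hydroxyls are masked in the flask as trimethylsilyl ethers and freed in the acidic work-up of each cycloaddition, so no separate protection steps are needed.

Key step: step 6

Remark on the chemistry: the transient TMS ethers (from N,O-bis(trimethylsilyl)acetamide, BSA) replace longer-lived phenol protecting groups; the target has no stereocenter, and the cycloadducts are racemic at a ketal carbon that is lost on aromatization.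

**Step 1**
Reactants: 1 methyl acetoacetate
Product: 2 methyl 3-(trimethylsilyloxy)but-2-enoate (E/Z mixture, geometry of no consequence)
Conditions: TMSCl, Et3N, hexane, rt
Reagents that add atoms: chlorotrimethylsilane, C[Si](C)(C)Cl
Why: Soft enolization of the beta-keto ester by Et3N and O-silylation of the enol should give the silyl enol ether, the standard first stage of 1,3-bis(silyloxy)diene preparation.

**Step 2**
Reactants: 2 methyl 3-(trimethylsilyloxy)but-2-enoate
Product: 3 1-methoxy-1,3-bis(trimethylsilyloxy)buta-1,3-diene (ketene-acetal geometry of no consequence)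
Conditions: LiN(iPr)2, THF, −78 °C; then TMSCl, −78 °C to rt; filtration from hexane, used directly
Reagents that add atoms: chlorotrimethylsilane, C[Si](C)(C)Cl
Why: Kinetic gamma-deprotonation of the vinylogous ester gives the extended dienolate, which TMSCl should trap on the ester oxygen (silyl ketene acetal formation).

**Step 3**
Reactants: 4 methyl orsellinate (methyl 2,4-dihydroxy-6-methylbenzoate); 5 but-2-ynoic acid
Product: 6 methyl 4-(but-2-ynoyloxy)-2-hydroxy-6-methylbenzoate
Conditions: DCC, DMAP (cat.), CH2Cl2, −20 °C to 0 °C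
Reagents that add atoms: none
Why: Steglich esterification should acylate only the 4-hydroxyl, because the 2-hydroxyl is hydrogen-bonded to and flanked by the ester carbonyl, and the small linear acid couples at low temperature before DMAP can attack the ynoate.

**Step 4**
Reactants: 6 methyl 4-(but-2-ynoyloxy)-2-hydroxy-6-methylbenzoate; 3 1-methoxy-1,3-bis(trimethylsilyloxy)buta-1,3-diene
Product: 10 methyl lecanorate (methyl 4-[(2,4-dihydroxy-6-methylbenzoyl)oxy]-2-hydroxy-6-methylbenzoate), via aryl TMS ether 7 (not isolated), via cyclohexa-1,4-diene cycloadduct 8 (not isolated), via tris-TMS didepside 9 (not isolated)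
Conditions: BSA (1.5 equiv), toluene, 60 °C; then 3 (3 equiv), 110–120 °C, sealed tube; then 1 M HCl, THF, 0 °C to rt
Reagents that add atoms: none
Why: After O-silylation of the chelated phenol, the ketene-acetal diene should add to the aryl ynoate in a regioselective thermal Diels–Alder reaction (CH2 terminus to the methyl-bearing beta carbon), and acid-promoted loss of methanol with cleavage of the TMS ethers aromatizes the adduct to ring B (Diels–Alder benzannulation to a resorcylate).

**Step 5**
Reactants: 10 methyl lecanorate; 5 but-2-ynoic acid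
Product: 11 methyl 4-{[4-(but-2-ynoyloxy)-2-hydroxy-6-methylbenzoyl]oxy}-2-hydroxy-6-methylbenzoate
Conditions: DCC, DMAP (cat.), THF/CH2Cl2, −20 °C to 0 °C
Reagents that add atoms: none
Why: Steglich esterification should take place at the 4'-hydroxyl, the only phenol of 10 not tied up in a hydrogen bond to an ortho ester carbonyl, and the unhindered alkynoic acid is an easy acyl donor.

**Step 6**
Reactants: 11 methyl 4-{[4-(but-2-ynoyloxy)-2-hydroxy-6-methylbenzoyl]oxy}-2-hydroxy-6-methylbenzoate; 3 1-methoxy-1,3-bis(trimethylsilyloxy)buta-1,3-diene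
Product: 15 methyl 4-({4-[(2,4-dihydroxy-6-methylbenzoyl)oxy]-2-hydroxy-6-methylbenzoyl}oxy)-2-hydroxy-6-methylbenzoate (target), via bis-TMS ether 12 (not isolated), via cyclohexa-1,4-diene cycloadduct 13 (not isolated), via tetrakis-TMS tridepside 14 (not isolated)
Conditions: BSA (2.5 equiv), toluene, 60 °C; then 3 (3 equiv), 110–120 °C, sealed tube; then 1 M HCl, THF, 0 °C to rt
Reagents that add atoms: none
Why: BSA first caps the two chelated phenols of 11 so that no acidic proton destroys the ketene acetal, and the electron-rich diene 3 then adds to the electron-poor alkyne of 12 in a thermal, strongly asynchronous [4+2] cycloaddition whose closest known relatives are the additions of 1-alkoxy-1,3-bis(silyloxy)dienes to alkyl alkynoates and allenoates that give resorcylates. Ring C is closed in this one intermolecular cycloaddition, which forms C5''–C6'' and C1''–C2'' and gives the cyclohexa-1,4-diene 13; 1,4-elimination of methanol from its mixed methyl silyl ketal, completed by acid, aromatizes it to 14, and the same aqueous acid cleaves the four aryl TMS ethers to 15. No stereocenter is set, since the ketal carbon of 13 is a transient racemic center erased on aromatization. The step needs regioselectivity, which polarization secures: the unsubstituted CH2 terminus of 3 carries the largest HOMO coefficient and attacks the methyl-bearing beta carbon of the ynoate, so the ketene-acetal carbon ends on the alpha carbon next to the carboxyl; it also needs chemoselectivity for the alkyne over the three ester carbonyls, which the absence of any Lewis acid secures, and loss of methanol instead of silanol, which Si–O cleavage before ketal collapse secures. The phenolic ester lowers the alkyne LUMO relative to an alkyl but-2-ynoate, and the crowded 2,6-disubstituted benzoate is assembled on an ester linkage already in place instead of by acylation with a hindered acid.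

**Compound list**
1 | methyl acetoacetate | COC(=O)CC(C)=O | starting material
2 | methyl 3-(trimethylsilyloxy)but-2-enoate (E/Z mixture) | COC(=O)C=C(C)O[Si](C)(C)C | intermediate
3 | 1-methoxy-1,3-bis(trimethylsilyloxy)buta-1,3-diene | COC(O[Si](C)(C)C)=CC(=C)O[Si](C)(C)C | intermediate
4 | methyl orsellinate (methyl 2,4-dihydroxy-6-methylbenzoate) | COC(=O)c1c(C)cc(O)cc1O | starting material
5 | but-2-ynoic acid | CC#CC(O)=O | starting material
6 | methyl 4-(but-2-ynoyloxy)-2-hydroxy-6-methylbenzoate | COC(=O)c1c(C)cc(OC(=O)C#CC)cc1O | intermediate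
7 | methyl 4-(but-2-ynoyloxy)-6-methyl-2-(trimethylsilyloxy)benzoate (not isolated) | COC(=O)c1c(C)cc(OC(=O)C#CC)cc1O[Si](C)(C)C | intermediate
8 | 4-(methoxycarbonyl)-3-methyl-5-(trimethylsilyloxy)phenyl 6-methoxy-2-methyl-4,6-bis(trimethylsilyloxy)cyclohexa-1,4-diene-1-carboxylate (racemic, not isolated) | COC1(O[Si](C)(C)C)C=C(O[Si](C)(C)C)CC(C)=C1C(=O)Oc1cc(C)c(C(=O)OC)c(O[Si](C)(C)C)c1 | intermediate
9 | methyl 4-{[6-methyl-2,4-bis(trimethylsilyloxy)benzoyl]oxy}-6-methyl-2-(trimethylsilyloxy)benzoate (not isolated) | COC(=O)c1c(C)cc(OC(=O)c2c(C)cc(O[Si](C)(C)C)cc2O[Si](C)(C)C)cc1O[Si](C)(C)C | intermediate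
10 | methyl lecanorate (methyl 4-[(2,4-dihydroxy-6-methylbenzoyl)oxy]-2-hydroxy-6-methylbenzoate) | COC(=O)c1c(C)cc(OC(=O)c2c(C)cc(O)cc2O)cc1O | intermediate
11 | methyl 4-{[4-(but-2-ynoyloxy)-2-hydroxy-6-methylbenzoyl]oxy}-2-hydroxy-6-methylbenzoate | COC(=O)c1c(C)cc(OC(=O)c2c(C)cc(OC(=O)C#CC)cc2O)cc1O | intermediate
12 | methyl 4-{[4-(but-2-ynoyloxy)-6-methyl-2-(trimethylsilyloxy)benzoyl]oxy}-6-methyl-2-(trimethylsilyloxy)benzoate (cycloaddition precursor, not isolated) | COC(=O)c1c(C)cc(OC(=O)c2c(C)cc(OC(=O)C#CC)cc2O[Si](C)(C)C)cc1O[Si](C)(C)C | intermediate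
13 | 4-{[4-(methoxycarbonyl)-3-methyl-5-(trimethylsilyloxy)phenoxy]carbonyl}-3-methyl-5-(trimethylsilyloxy)phenyl 6-methoxy-2-methyl-4,6-bis(trimethylsilyloxy)cyclohexa-1,4-diene-1-carboxylate (racemic, not isolated) | COC1(O[Si](C)(C)C)C=C(O[Si](C)(C)C)CC(C)=C1C(=O)Oc1cc(C)c(C(=O)Oc2cc(C)c(C(=O)OC)c(O[Si](C)(C)C)c2)c(O[Si](C)(C)C)c1 | intermediate
14 | 2,2',2'',4''-tetrakis-O-(trimethylsilyl) derivative of the target (not isolated) | COC(=O)c1c(C)cc(OC(=O)c2c(C)cc(OC(=O)c3c(C)cc(O[Si](C)(C)C)cc3O[Si](C)(C)C)cc2O[Si](C)(C)C)cc1O[Si](C)(C)C | intermediate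
15 | methyl 4-({4-[(2,4-dihydroxy-6-methylbenzoyl)oxy]-2-hydroxy-6-methylbenzoyl}oxy)-2-hydroxy-6-methylbenzoate | COC(=O)c1c(C)cc(OC(=O)c2c(C)cc(OC(=O)c3c(C)cc(O)cc3O)cc2O)cc1O | target

**Step count**
Total: 6 steps. Longest linear sequence: 5 steps (steps 1, 2, 4, 5, 6 from methyl acetoacetate; 4 steps from methyl orsellinate).

**Steps most likely to fail**

Step 6. The cycloaddition onto the beta-methyl ynoate may be slower than thermal decay of the diene. Conjugate addition may also stop before ring closure, or silanol may be lost in place of methanol and leave a 2''-O-methyl ether. The fallback sets out from 10 and returns at 15 by classical depside coupling. Methyl orsellinate 4 is dibenzylated (BnBr, K2CO3, DMF, 60 °C) to methyl 2,4-bis(benzyloxy)-6-methylbenzoate F1. Saponification (KOH, DMSO/H2O, 90 °C) gives 2,4-bis(benzyloxy)-6-methylbenzoic acid F2. F2 is condensed with the free 4'-hydroxyl of 10 through its mixed trifluoroacetic anhydride (TFAA, toluene, rt) to the 2'',4''-di-O-benzyl tridepside F3. Hydrogenolysis (H2, Pd/C, EtOAc, rt) of the two benzyl ethers then gives 15.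

Step 4. The same slow cycloaddition may occur, and incomplete silylation of the chelated phenol would protonate and consume the diene. The fallback sets out from 4 and returns at 10. Acid F2, made from 4 through F1 as above, is condensed with the 4-hydroxyl of 4 (TFAA, toluene, rt) to methyl 4-{[2,4-bis(benzyloxy)-6-methylbenzoyl]oxy}-2-hydroxy-6-methylbenzoate F4, and hydrogenolysis (H2, Pd/C, EtOAc, rt) gives 10.

Step 5. DMAP may add to the activated ynoate and trigger isomerization or oligomerization, a phenol may add in conjugate fashion to the ynoate, or more than one hydroxyl may be acylated. The fallback sets out from 10 and 5 and returns at 11 without carbodiimide or nucleophilic catalyst. Acid 5 is converted with oxalyl chloride (cat. DMF, CH2Cl2, 0 °C) into but-2-ynoyl chloride F5, which acylates the most acidic, non-chelated 4'-phenol of 10 in the presence of 2,6-lutidine (THF, −20 °C).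

**Further compounds**
F1 | step 6 | methyl 2,4-bis(benzyloxy)-6-methylbenzoate | COC(=O)c1c(C)cc(OCc2ccccc2)cc1OCc1ccccc1
F2 | step 6 | 2,4-bis(benzyloxy)-6-methylbenzoic acid | OC(=O)c1c(C)cc(OCc2ccccc2)cc1OCc1ccccc1
F3 | step 6 | methyl 4-({4-[(2,4-bis(benzyloxy)-6-methylbenzoyl)oxy]-2-hydroxy-6-methylbenzoyl}oxy)-2-hydroxy-6-methylbenzoate | COC(=O)c1c(C)cc(OC(=O)c2c(C)cc(OC(=O)c3c(C)cc(OCc4ccccc4)cc3OCc3ccccc3)cc2O)cc1O
F4 | step 4 | methyl 4-{[2,4-bis(benzyloxy)-6-methylbenzoyl]oxy}-2-hydroxy-6-methylbenzoate | COC(=O)c1c(C)cc(OC(=O)c2c(C)cc(OCc3ccccc3)cc2OCc2ccccc2)cc1O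
F5 | step 5 | but-2-ynoyl chloride | CC#CC(Cl)=O
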